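## Analysis of the target

The target 27 is a tetrahydropyran (ring atoms O1, C2, C3, C4, C5, C6). C2 carries a 4-hydroxyphenyl group, C3 an (E)-3-(4-hydroxyphenyl)prop-2-enyl (cinnamyl) chain, and C5 an exocyclic carbinol carbon C7 that bears OH and a third 4-hydroxyphenyl ring; C4 and C6 are plain methylene groups. There are four stereocentres, C2 (R), C3 (S), C5 (R) and C7 (R), and the three ring substituents at C2, C3 and C5 are all on the same face. Every chair therefore has at least one of them axial (C2-aryl axial with C3/C5 diequatorial, or C3/C5 diaxial), so equilibration cannot be trusted to give this isomer. The stereocentres fall into two pairs, C2/C3 and C5/C7, separated by the C4 methylene on one side and by O1–C6 on the other, so neither pair can pass its configuration to the other. The sensitive groups are three free phenols, two p-hydroxybenzylic C–O bonds (C2–O1 and C7–OH) that ionise to quinone methides under acid or forcing base, and the E-styrenyl double bond, which would compete in any alkene oxidation if it were present early. The difficulty is to close an all-cis ring without thermodynamic help while setting C5/C7 far from C2/C3. The strategy rests on the pair C5/C7: a ring carbon whose new bond runs to C4, next to a benzylic carbon bearing oxygen, is what backside opening of a trans aryl epoxide at its non-benzylic carbon delivers. C4 is an unfunctionalised methylene that can carry a removable sulfonyl group while it acts as the nucleophile.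

## Retrosynthetic reasoning

**27 from 26.** The three phenols are unmasked last, because the free p-hydroxybenzylic system is the most fragile form of the molecule. All three are carried as triisopropylsilyl ethers; the smaller tert-butyldimethylsilyl group on a phenol is too easily passed to an alkoxide or lost at the basic pH of the epoxidation, and both occur on the way to 26.

**26 from 23 and 25.** The styrenyl C=C of the C3 side chain is cut (cross-metathesis). It is cut there because that alkene is the same kind of trans aryl alkene as the one that must be epoxidised, so it cannot be present at that stage. A terminal allyl group is a poor dioxirane substrate and is inert in all the ionic steps. Styrene 25 comes from aldehyde 2 by methylenation with ylide 24, so one aromatic building block is used for two rings.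

**23 from 22.** The C4–S bond is cut. The sulfonyl group exists only to make C4 nucleophilic; its configuration does not matter, and because no leaving group sits β to C4 a single-electron reduction should remove it without elimination.

**22 from 19 (key disconnection).** The ring bond C4–C5 is cut. C4 is the only ring carbon with neither a stereocentre nor a heteroatom, so a carbanion can be placed there and erased afterwards, and C5–C7 is the pattern an epoxide opening leaves behind. The stereogenic ring bonds (O1–C2, C2–C3) are better made in open-chain form. The forward step must close the ring at C5 rather than at benzylic C7, with inversion, which fixes C5 and leaves the oxygen on C7.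

**19 from 18.** The epoxide is taken back to the (E)-cinnamyl ether. One reagent-controlled oxygen transfer sets C5 and C7 together. The required (2S,3S) epoxide calls for the catalyst enantiomer opposite to the one in common use, and the forward step must distinguish the trans aryl alkene from the terminal one.

**18 from 17, and 17 from 11 and 15.** The sulfone is taken back to sulfide 17, and the O1–C6 ether bond is cut to give alkoxide 16 (from alcohol 11) and allylic bromide 15. Oxidation at sulfur comes after the etherification, so that the alkoxide-forming step meets no acidic C–H, and before the epoxidation, so that the epoxide never sees the peroxide. C2 is not touched in the ether formation, so its configuration is safe. Bromide 15 comes from ester 12 through 13 and 14.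

**11 from 10, 10 from 9, 9 from 6 and 2.** The C4–S bond goes back to the primary hydroxyl of diol 10, and 10 to the aldol adduct 9. Cutting C2–C3 in 9 gives imide 6 and aldehyde 2; a boron syn-aldol under control of the (R)-auxiliary 4 sets C2 and C3. Imide 6 comes from acid 3 and 4 through anhydride 5, and aldehyde 2 from 4-hydroxybenzaldehyde 1.

## Alternatives that were turned down

**Alternative 1:** Both C2–C3 and C5–C7 are cut at once. C3, C4, C5 and the two attached carbonyl carbons come from the glutaryl bis-imide A1, and both carbinol carbons from the silylated aldehyde A2. In the forward step both imide arms are enolised under soft conditions (MgCl2, Et3N, Me3SiCl) and add to two molecules of A2 with anti-aldol sense at each end, giving the twofold-symmetric diol A3 after desilylating work-up.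
- For: one operation makes two C–C bonds and all four stereocentres from very cheap materials. The aldehyde is non-enolisable, which suits this aldol variant. Because A3 is twofold symmetric, either end can be addressed first with the same result, and δ-lactonisation onto the far imide would even close the right ring.
- Against: after the key step almost every carbon is at the wrong oxidation level. The carbonyl on C5 must become the C6 methylene bonded to O1. The carbonyl on C3 must become the saturated CH2 of the side chain and then be extended by an aryl-vinyl unit. That means reducing a lactone to a cyclic ether under hydride and Lewis-acid conditions beside two ionisable benzylic C–O bonds, and homologating through a β-hydroxy aldehyde that can undergo retro-aldol cleavage or epimerise at C3.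
- Comparison: on stereocentre economy Alternative 1 is clearly stronger (one stereo-defining step against three) and it has no regiochemical question. The chosen strategy offers instead carbons that are already at their final oxidation level (allyl for cinnamyl, C6 an ether methylene from the start), so after ring closure only one group is removed and one chain extended.

**Alternative 2:** O1–C6 is cut and C3–C6 are seen as the four carbons of a furan, in the 2,4-disubstituted furyl carbinol A4. In the forward step bromide-mediated anodic methoxylation of the furan (NH4Br, methanol, carbon anode) and aqueous acid unmask an ene-1,4-dicarbonyl, and the carbinol oxygen closes onto the former furan C5 to give pyranone A5.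
- For: the whole ring arises in one robust, scalable, reagent-free oxidation from a flat precursor that is easy to make in enantio-enriched form. Every ring carbon carries a handle (C3 ketone for the side chain, C7 ketone for the carbinol), and no regiochemical question arises.
- Against: A5 holds only the C2 stereocentre, and that centre is benzylic, α to oxygen and α to the C3 ketone, so it is prone to enolisation. C3, C5 and C7 would all be set later by substrate-controlled additions and reductions on a ring whose all-cis isomer is not the stable one. Three oxygen functions must be removed or changed, among them the C6 lactol hydroxyl by ionic reduction under acid next to the ionisable C2–O bond. The acyl-substituted furan is also harder to oxidise at the anode than the silyloxyarenes in the same molecule.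
- Comparison: Alternative 2 is stronger on the reliability and scale of the ring construction. The chosen strategy sets three of the four stereocentres by reagents and the fourth by a stereospecific substitution, and has no carbonyl to delete.

**Alternative 3:** C5–C6 and the C7–O bond are cut, leading to the (E)-styrene A6 and formaldehyde. In the forward step a confined chiral imidodiphosphorimidate Brønsted acid lets formaldehyde add to the styrene, forming C5–C6 and C7–O, and a second formaldehyde closes the 1,3-dioxane A7.
- For: it is a catalytic asymmetric C–C bond formation that sets C5 and C7 together and delivers C6–OH and C7–OH already protected. It needs no strong base and no labile epoxide, and acetates temper the arenes.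
- Against: the dioxane is not a ring of the target. It must be cleaved, and a methylene acetal needs the strong acid that the benzylic C7–O and C2–O bonds tolerate poorly. C6–OH and C7–OH must then be told apart, C6 activated and O1–C6 closed in a separate etherification, several steps that add nothing to the skeleton. The substrate also offers a second alkene to the Prins chemistry and a benzylic acetate at C2 that can ionise. It is a 1,2-disubstituted styrene with a branched substituent, whose match with the catalyst pocket is unknown.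
- Comparison: Alternative 3 is stronger in that its stereo-defining step forms a C–C bond by catalysis and avoids the regiochemical question of a carbanion at an aryl epoxide. The chosen strategy closes the target's own ring in the stereo-defining step and needs only a desulfonylation afterwards.

Key step: step 12

Remark on the chemistry: the epoxidation catalyst of step 11 is the L-fructose-derived enantiomer of the usual ketone (accessible from L-sorbose); it is used in substoichiometric amount and has no compound number, and methyl (E)-4-hydroxycinnamate 12 is taken as the purchasable form of 4-hydroxycinnamic acid.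

## Route

Step 1
Reactants: 1 4-hydroxybenzaldehyde
Product: 2 4-(triisopropylsilyloxy)benzaldehyde
Conditions: i-Pr3SiCl (1.1 equiv), imidazole (2.2 equiv), DMF, 0 °C → rt
Reagents that add atoms: triisopropylsilyl chloride, CC(C)[Si](Cl)(C(C)C)C(C)C
Why: Imidazole-promoted O-silylation of a phenol. The bulky triisopropylsilyl ether is chosen because it resists transfer to alkoxides (steps 9 and 12) and the basic aqueous medium of step 11.

Step 2
Reactants: 3 pent-4-enoic acid; 4 (R)-4-benzyl-2-oxazolidinone
Product: 6 (R)-4-benzyl-3-(pent-4-enoyl)oxazolidin-2-one, via pent-4-enoic pivalic anhydride 5 (not isolated)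
Conditions: t-BuCOCl (1.1 equiv), Et3N (2.5 equiv), THF, −20 °C; then LiCl (1.1 equiv), 4, −20 °C → rt
Reagents that add atoms: none
Why: Mixed-anhydride N-acylation of the oxazolidinone. LiCl and Et3N make the carbamate nitrogen nucleophilic enough to attack the less hindered acyl group of 5, so no strong base is needed.

Step 3
Reactants: 6 (R)-4-benzyl-3-(pent-4-enoyl)oxazolidin-2-one; 2 4-(triisopropylsilyloxy)benzaldehyde
Product: 9 (R)-4-benzyl-3-[(2R)-2-{(R)-hydroxy[4-(triisopropylsilyloxy)phenyl]methyl}pent-4-enoyl]oxazolidin-2-one, via Z-dibutylboron enolate 7 (not isolated), via dibutylboron aldolate 8 (not isolated)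
Conditions: n-Bu2BOTf (1.2 equiv), i-Pr2NEt (1.4 equiv), CH2Cl2, −78 → 0 °C; 2 (1.1 equiv), −78 → 0 °C; pH 7 phosphate buffer, MeOH, 30% H2O2, 0 °C
Reagents that add atoms: none
Why: Evans boron syn-aldol reaction. The Z-enolate 7 reacts through a closed Zimmerman–Traxler chair in which the aldehyde approaches the enolate face away from the benzyl group of the (R)-auxiliary, which sets C3 and C2 as the (2R,3R) syn pair. The aldehyde cannot enolise and the terminal alkene is inert.

Step 4
Reactants: 9 (R)-4-benzyl-3-[(2R)-2-{(R)-hydroxy[4-(triisopropylsilyloxy)phenyl]methyl}pent-4-enoyl]oxazolidin-2-one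
Product: 10 (1R,2S)-2-allyl-1-[4-(triisopropylsilyloxy)phenyl]propane-1,3-diol
Conditions: LiBH4 (2 equiv), MeOH (2 equiv), THF, 0 °C
Reagents that add atoms: none
Why: Reductive cleavage of the N-acyl oxazolidinone. Hydride attacks the exocyclic carbonyl, the auxiliary 4 is released for recovery, and the cold, weakly basic medium should leave C3 and the aldol linkage intact.

Step 5
Reactants: 10 (1R,2S)-2-allyl-1-[4-(triisopropylsilyloxy)phenyl]propane-1,3-diol
Product: 11 (1R,2R)-2-[(phenylsulfanyl)methyl]-1-[4-(triisopropylsilyloxy)phenyl]pent-4-en-1-ol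
Conditions: PhSSPh (1.5 equiv), n-Bu3P (1.5 equiv), THF, 0 °C → rt
Reagents that add atoms: diphenyl disulfide, c1ccc(SSc2ccccc2)cc1
Why: Hata reaction. The thiophosphonium salt activates the less hindered primary hydroxyl as an oxyphosphonium ion, which thiolate displaces by SN2; the hindered secondary benzylic hydroxyl should stay free.

Step 6
Reactants: 12 methyl (E)-3-(4-hydroxyphenyl)prop-2-enoate
Product: 13 methyl (E)-3-[4-(triisopropylsilyloxy)phenyl]prop-2-enoate
Conditions: i-Pr3SiCl (1.1 equiv), imidazole (2.2 equiv), DMF, rt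
Reagents that add atoms: triisopropylsilyl chloride, CC(C)[Si](Cl)(C(C)C)C(C)C
Why: O-Silylation of the phenol as in step 1, so that all three phenols carry the same group and fall in one final operation.

Step 7
Reactants: 13 methyl (E)-3-[4-(triisopropylsilyloxy)phenyl]prop-2-enoate
Product: 14 (E)-3-[4-(triisopropylsilyloxy)phenyl]prop-2-en-1-ol
Conditions: (i-Bu)2AlH (2.3 equiv), CH2Cl2, −78 °C; aq. potassium sodium tartrate
Reagents that add atoms: none
Why: 1,2-Reduction of an α,β-unsaturated ester by the aluminium hydride gives the allylic alcohol without touching the double bond or its E geometry.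

Step 8
Reactants: 14 (E)-3-[4-(triisopropylsilyloxy)phenyl]prop-2-en-1-ol
Product: 15 (E)-1-(3-bromoprop-1-enyl)-4-(triisopropylsilyloxy)benzene
Conditions: CBr4 (1.2 equiv), PPh3 (1.25 equiv), CH2Cl2, −20 → 0 °C; short filtration, used at once
Reagents that add atoms: tetrabromomethane, BrC(Br)(Br)Br
Why: Appel bromination under neutral conditions. The electron-rich cinnamyl bromide ionises easily, so it is not stored but used directly in step 9.

Step 9
Reactants: 11 (1R,2R)-2-[(phenylsulfanyl)methyl]-1-[4-(triisopropylsilyloxy)phenyl]pent-4-en-1-ol; 15 (E)-1-(3-bromoprop-1-enyl)-4-(triisopropylsilyloxy)benzene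
Product: 17 {4-[(E)-3-{(1R,2R)-2-[(phenylsulfanyl)methyl]-1-[4-(triisopropylsilyloxy)phenyl]pent-4-enyloxy}prop-1-enyl]phenoxy}triisopropylsilane, via potassium alkoxide 16 (not isolated)
Conditions: KN(SiMe3)2 (1.05 equiv), THF, −78 °C; then 15 (1.3 equiv), −78 → 0 °C
Reagents that add atoms: none
Why: Williamson ether synthesis. Alkoxide 16 displaces bromide at the primary allylic carbon by SN2, which keeps the E alkene and forms O1–C6 without touching C2. At the sulfide stage the substrate has no acidic C–H, so O-alkylation is the only course.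

Step 10
Reactants: 17 {4-[(E)-3-{(1R,2R)-2-[(phenylsulfanyl)methyl]-1-[4-(triisopropylsilyloxy)phenyl]pent-4-enyloxy}prop-1-enyl]phenoxy}triisopropylsilane
Product: 18 {4-[(E)-3-{(1R,2R)-2-[(phenylsulfonyl)methyl]-1-[4-(triisopropylsilyloxy)phenyl]pent-4-enyloxy}prop-1-enyl]phenoxy}triisopropylsilane
Conditions: (NH4)6Mo7O24·4H2O (10 mol %), 30% aq. H2O2 (5 equiv), EtOH, 0 °C → rt
Reagents that add atoms: hydrogen peroxide, OO
Why: Molybdate-catalysed oxidation of a sulfide to the sulfone through the sulfoxide. The peroxomolybdate attacks sulfur far faster than unactivated or styrenyl alkenes, so both double bonds should survive.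

Step 11
Reactants: 18 {4-[(E)-3-{(1R,2R)-2-[(phenylsulfonyl)methyl]-1-[4-(triisopropylsilyloxy)phenyl]pent-4-enyloxy}prop-1-enyl]phenoxy}triisopropylsilane
Product: 19 triisopropyl{4-[(2S,3S)-3-({(1R,2R)-2-[(phenylsulfonyl)methyl]-1-[4-(triisopropylsilyloxy)phenyl]pent-4-enyloxy}methyl)oxiran-2-yl]phenoxy}silane
Conditions: L-fructose-derived Shi ketone (1,2:4,5-di-O-isopropylidene-β-L-erythro-2,3-hexodiulo-2,6-pyranose, 30 mol %), Oxone (2KHSO5·KHSO4·K2SO4, 1.5 equiv KHSO5), K2CO3, Bu4NHSO4 (cat.), MeCN–CH2(OMe)2, aq. Na2B4O7/Na2EDTA buffer (pH about 10.5), 0 °C; cold basic work-up, no acidic silica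
Reagents that add atoms: Oxone (potassium peroxymonosulfate), [K+].[O-]S(=O)(=O)OO
Why: Shi asymmetric epoxidation. The chiral dioxirane formed from the ketone and KHSO5 passes oxygen to one face of the trans aryl alkene through a spiro transition state, setting C5 and C7 together. The common D-fructose ketone gives (R,R) epoxides from trans aryl alkenes, so its L-fructose-derived enantiomer is needed for the (2S,3S) epoxide. The electron-rich trans-disubstituted alkene should react well ahead of the terminal one, and the basic buffer protects the epoxide from acid.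

Step 12
Reactants: 19 triisopropyl{4-[(2S,3S)-3-({(1R,2R)-2-[(phenylsulfonyl)methyl]-1-[4-(triisopropylsilyloxy)phenyl]pent-4-enyloxy}methyl)oxiran-2-yl]phenoxy}silane
Product: 22 (R)-{(2R,3R,5R)-3-allyl-4-(phenylsulfonyl)-2-[4-(triisopropylsilyloxy)phenyl]tetrahydro-2H-pyran-5-yl}[4-(triisopropylsilyloxy)phenyl]methanol (C4 epimers; ring numbered as in the analysis), via C4-lithiated sulfone 20 (not isolated), via lithium C7-alkoxide 21 (not isolated)
Conditions: LiN(SiMe3)2 (2.0 equiv), THF, −78 → 0 °C; aq. NH4Cl
Reagents that add atoms: none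
Why: The amide base removes a proton from C4, the only carbon acid within its reach (α to the sulfonyl group), in an equilibrium that the irreversible ring closure drains. The α-sulfonyl carbanion 20 attacks the epoxide carbon C5 from the side opposite the C5–O bond in an intramolecular SN2 reaction, forming C4–C5 and leaving the oxygen on C7 as alkoxide 21, which is protonated on work-up. The closest known reaction type is the exo-mode cyclisation of epoxy sulfones, the sulfone counterpart of the epoxynitrile cyclisation. The tetrahydropyran ring (C4, C3, C2, O1, C6, C5) closes in the 6-exo-tet mode, the breaking C5–O bond lying outside the new ring. The one new stereocentre, C5, is fixed by the (2S,3S) epoxide through inversion; C7 keeps the configuration from step 11 and C2/C3 are untouched, so the all-cis ring follows from stereospecificity alone, although the chair-like transition state must carry the C2 aryl group axial. C4 forms as both epimers, which does not matter. The step needs attack at C5 and not at benzylic C7: the seven-membered endo transition state reaches the collinear backside geometry less easily than the six-membered one, and the medium (a lithium amide in THF, no added Lewis acid) gives the benzylic C7–O bond little help to ionise. No leaving group sits β to C4, so elimination cannot compete, and the triisopropylsilyl ethers should withstand the alkoxide formed.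

Step 13
Reactants: 22 (R)-{(2R,3R,5R)-3-allyl-4-(phenylsulfonyl)-2-[4-(triisopropylsilyloxy)phenyl]tetrahydro-2H-pyran-5-yl}[4-(triisopropylsilyloxy)phenyl]methanol (C4 epimers)
Product: 23 (R)-{(2R,3S,5R)-3-allyl-2-[4-(triisopropylsilyloxy)phenyl]tetrahydro-2H-pyran-5-yl}[4-(triisopropylsilyloxy)phenyl]methanol
Conditions: SmI2 (6 equiv), HMPA (12 equiv), MeOH (4 equiv), THF, −20 °C → rt
Reagents that add atoms: none
Why: Reductive desulfonylation. Electron transfer from divalent samarium to the aryl sulfone breaks the C4–S bond, and the C4 radical is reduced and protonated. C3 and C5 carry no leaving group, so no alkene can form, and both C4 epimers converge on one compound (the descriptor at C3 changes from R to S only because the sulfonyl group is gone).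

Step 14
Reactants: 2 4-(triisopropylsilyloxy)benzaldehyde
Product: 25 triisopropyl(4-vinylphenoxy)silane, via methylenetriphenylphosphorane 24 (not isolated)
Conditions: Ph3PCH3Br (1.3 equiv), KOt-Bu (1.25 equiv), THF, 0 °C; then 2, 0 °C → rt
Reagents that add atoms: methyltriphenylphosphonium bromide, C[P+](c1ccccc1)(c1ccccc1)c1ccccc1.[Br-]
Why: Wittig methylenation of an aromatic aldehyde with the preformed non-stabilised ylide; the aryl silyl ether is inert once the base has been consumed.

Step 15
Reactants: 23 (R)-{(2R,3S,5R)-3-allyl-2-[4-(triisopropylsilyloxy)phenyl]tetrahydro-2H-pyran-5-yl}[4-(triisopropylsilyloxy)phenyl]methanol; 25 triisopropyl(4-vinylphenoxy)silane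
Product: 26 (R)-{(2R,3S,5R)-2-[4-(triisopropylsilyloxy)phenyl]-3-{(E)-3-[4-(triisopropylsilyloxy)phenyl]prop-2-enyl}tetrahydro-2H-pyran-5-yl}[4-(triisopropylsilyloxy)phenyl]methanol
Conditions: second-generation Hoveyda–Grubbs catalyst (H2IMes)Cl2Ru=CH(C6H4-2-O-i-Pr) (5 mol %), 25 (4 equiv), CH2Cl2, 40 °C
Reagents that add atoms: none
Why: Olefin cross-metathesis of a terminal alkene with an excess of a styrene; loss of ethene drives it and the conjugated disubstituted product should form as the E isomer. The free secondary alcohol and the silyl ethers are tolerated by the ruthenium carbene.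

Step 16
Reactants: 26 (R)-{(2R,3S,5R)-2-[4-(triisopropylsilyloxy)phenyl]-3-{(E)-3-[4-(triisopropylsilyloxy)phenyl]prop-2-enyl}tetrahydro-2H-pyran-5-yl}[4-(triisopropylsilyloxy)phenyl]methanol
Product: 27 4-[(E)-3-{(2R,3S,5R)-5-[(R)-hydroxy(4-hydroxyphenyl)methyl]-2-(4-hydroxyphenyl)tetrahydro-2H-pyran-3-yl}prop-1-enyl]phenol (CNP0182155.1)
Conditions: n-Bu4NF (4 equiv), AcOH (4 equiv), THF, 0 °C → rt; pH 7 phosphate buffer
Reagents that add atoms: none
Why: Fluoride-induced cleavage of the three aryl silyl ethers. Acetic acid protonates each phenoxide as it forms, so the p-hydroxybenzylic C7–OH and C2–O1 bonds are not driven towards quinone methides and no stereocentre is touched.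

## Compound list

1 | 4-hydroxybenzaldehyde | O=Cc1ccc(O)cc1 | starting material
2 | 4-(triisopropylsilyloxy)benzaldehyde | O=Cc1ccc(O[Si](C(C)C)(C(C)C)C(C)C)cc1 | intermediate
3 | pent-4-enoic acid | C=CCCC(=O)O | starting material
4 | (R)-4-benzyl-2-oxazolidinone | O=C1N[C@H](Cc2ccccc2)CO1 | starting material
5 | pent-4-enoic pivalic anhydride (not isolated) | C=CCCC(=O)OC(=O)C(C)(C)C | intermediate
6 | (R)-4-benzyl-3-(pent-4-enoyl)oxazolidin-2-one | C=CCCC(=O)N1[C@H](Cc2ccccc2)COC1=O | intermediate
7 | Z-dibutylboron enolate of 6 (not isolated) | C=CC/C=C(\OB(CCCC)CCCC)N1[C@H](Cc2ccccc2)COC1=O | intermediate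
8 | dibutylboron aldolate of 9 (not isolated) | C=CC[C@@H](C(=O)N1[C@H](Cc2ccccc2)COC1=O)[C@@H](OB(CCCC)CCCC)c1ccc(O[Si](C(C)C)(C(C)C)C(C)C)cc1 | intermediate
9 | (R)-4-benzyl-3-[(2R)-2-{(R)-hydroxy[4-(triisopropylsilyloxy)phenyl]methyl}pent-4-enoyl]oxazolidin-2-one | C=CC[C@@H](C(=O)N1[C@H](Cc2ccccc2)COC1=O)[C@@H](O)c1ccc(O[Si](C(C)C)(C(C)C)C(C)C)cc1 | intermediate
10 | (1R,2S)-2-allyl-1-[4-(triisopropylsilyloxy)phenyl]propane-1,3-diol | C=CC[C@@H](CO)[C@@H](O)c1ccc(O[Si](C(C)C)(C(C)C)C(C)C)cc1 | intermediate
11 | (1R,2R)-2-[(phenylsulfanyl)methyl]-1-[4-(triisopropylsilyloxy)phenyl]pent-4-en-1-ol | C=CC[C@@H](CSc1ccccc1)[C@@H](O)c1ccc(O[Si](C(C)C)(C(C)C)C(C)C)cc1 | intermediate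
12 | methyl (E)-3-(4-hydroxyphenyl)prop-2-enoate | COC(=O)/C=C/c1ccc(O)cc1 | starting material
13 | methyl (E)-3-[4-(triisopropylsilyloxy)phenyl]prop-2-enoate | COC(=O)/C=C/c1ccc(O[Si](C(C)C)(C(C)C)C(C)C)cc1 | intermediate
14 | (E)-3-[4-(triisopropylsilyloxy)phenyl]prop-2-en-1-ol | OC/C=C/c1ccc(O[Si](C(C)C)(C(C)C)C(C)C)cc1 | intermediate
15 | (E)-1-(3-bromoprop-1-enyl)-4-(triisopropylsilyloxy)benzene | BrC/C=C/c1ccc(O[Si](C(C)C)(C(C)C)C(C)C)cc1 | intermediate
16 | potassium alkoxide of 11 (not isolated) | C=CC[C@@H](CSc1ccccc1)[C@@H]([O-])c1ccc(O[Si](C(C)C)(C(C)C)C(C)C)cc1.[K+] | intermediate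
17 | {4-[(E)-3-{(1R,2R)-2-[(phenylsulfanyl)methyl]-1-[4-(triisopropylsilyloxy)phenyl]pent-4-enyloxy}prop-1-enyl]phenoxy}triisopropylsilane | C=CC[C@@H](CSc1ccccc1)[C@@H](OC/C=C/c1ccc(O[Si](C(C)C)(C(C)C)C(C)C)cc1)c1ccc(O[Si](C(C)C)(C(C)C)C(C)C)cc1 | intermediate
18 | {4-[(E)-3-{(1R,2R)-2-[(phenylsulfonyl)methyl]-1-[4-(triisopropylsilyloxy)phenyl]pent-4-enyloxy}prop-1-enyl]phenoxy}triisopropylsilane | C=CC[C@@H](CS(=O)(=O)c1ccccc1)[C@@H](OC/C=C/c1ccc(O[Si](C(C)C)(C(C)C)C(C)C)cc1)c1ccc(O[Si](C(C)C)(C(C)C)C(C)C)cc1 | intermediate
19 | triisopropyl{4-[(2S,3S)-3-({(1R,2R)-2-[(phenylsulfonyl)methyl]-1-[4-(triisopropylsilyloxy)phenyl]pent-4-enyloxy}methyl)oxiran-2-yl]phenoxy}silane | C=CC[C@@H](CS(=O)(=O)c1ccccc1)[C@@H](OC[C@@H]1O[C@H]1c1ccc(O[Si](C(C)C)(C(C)C)C(C)C)cc1)c1ccc(O[Si](C(C)C)(C(C)C)C(C)C)cc1 | intermediate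
20 | C4-lithiated sulfone of 19 (not isolated) | C=CC[C@@H](C([Li])S(=O)(=O)c1ccccc1)[C@@H](OC[C@@H]1O[C@H]1c1ccc(O[Si](C(C)C)(C(C)C)C(C)C)cc1)c1ccc(O[Si](C(C)C)(C(C)C)C(C)C)cc1 | intermediate
21 | lithium C7-alkoxide of 22 (not isolated) | C=CC[C@H]1C(S(=O)(=O)c2ccccc2)[C@@H]([C@@H](O[Li])c2ccc(O[Si](C(C)C)(C(C)C)C(C)C)cc2)CO[C@H]1c1ccc(O[Si](C(C)C)(C(C)C)C(C)C)cc1 | intermediate
22 | (R)-{(2R,3R,5R)-3-allyl-4-(phenylsulfonyl)-2-[4-(triisopropylsilyloxy)phenyl]tetrahydro-2H-pyran-5-yl}[4-(triisopropylsilyloxy)phenyl]methanol (C4 epimers) | C=CC[C@H]1C(S(=O)(=O)c2ccccc2)[C@@H]([C@@H](O)c2ccc(O[Si](C(C)C)(C(C)C)C(C)C)cc2)CO[C@H]1c1ccc(O[Si](C(C)C)(C(C)C)C(C)C)cc1 | intermediate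
23 | (R)-{(2R,3S,5R)-3-allyl-2-[4-(triisopropylsilyloxy)phenyl]tetrahydro-2H-pyran-5-yl}[4-(triisopropylsilyloxy)phenyl]methanol | C=CC[C@H]1C[C@@H]([C@@H](O)c2ccc(O[Si](C(C)C)(C(C)C)C(C)C)cc2)CO[C@H]1c1ccc(O[Si](C(C)C)(C(C)C)C(C)C)cc1 | intermediate
24 | methylenetriphenylphosphorane (not isolated) | C=P(c1ccccc1)(c1ccccc1)c1ccccc1 | intermediate
25 | triisopropyl(4-vinylphenoxy)silane | C=Cc1ccc(O[Si](C(C)C)(C(C)C)C(C)C)cc1 | intermediate
26 | (R)-{(2R,3S,5R)-2-[4-(triisopropylsilyloxy)phenyl]-3-{(E)-3-[4-(triisopropylsilyloxy)phenyl]prop-2-enyl}tetrahydro-2H-pyran-5-yl}[4-(triisopropylsilyloxy)phenyl]methanol | CC(C)[Si](Oc1ccc(/C=C/C[C@H]2C[C@@H]([C@@H](O)c3ccc(O[Si](C(C)C)(C(C)C)C(C)C)cc3)CO[C@H]2c2ccc(O[Si](C(C)C)(C(C)C)C(C)C)cc2)cc1)(C(C)C)C(C)C | intermediate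
27 | 4-[(E)-3-{(2R,3S,5R)-5-[(R)-hydroxy(4-hydroxyphenyl)methyl]-2-(4-hydroxyphenyl)tetrahydro-2H-pyran-3-yl}prop-1-enyl]phenol | Oc1ccc(/C=C/C[C@H]2C[C@@H]([C@@H](O)c3ccc(O)cc3)CO[C@H]2c2ccc(O)cc2)cc1 | target

## Step count and least certain steps

Total step count: 16. Longest linear sequence: 11 steps (steps 1, 3, 4, 5, 9, 10, 11, 12, 13, 15, 16 from 1; the same length from 3 through step 2).

**Step 12 (key step).**
- What may go wrong: the carbanion may attack the benzylic epoxide carbon C7 (endo closure to a seven-membered ring), or lithium may assist ionisation of the benzylic C–O bond. Both are favoured by the electron-releasing silyloxy group. The closure may also be slow because the transition state must carry the C2 aryl group axial.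
- Fallback: the same closure on an electron-poor aryl epoxide, setting out from 12 and alkoxide 16 and coming back at 23. Ester 12 is sulfonylated (PhSO2Cl, Et3N) to methyl (E)-3-[4-(phenylsulfonyloxy)phenyl]prop-2-enoate F1, reduced with (i-Bu)2AlH to (E)-3-[4-(phenylsulfonyloxy)phenyl]prop-2-en-1-ol F2 and brominated (CBr4, PPh3) to (E)-3-[4-(phenylsulfonyloxy)phenyl]prop-2-enyl bromide F3. Alkoxide 16 is alkylated with F3 to the ether sulfide F4, which is oxidised as in step 10 to the sulfone F5 and epoxidised as in step 11 to the (2S,3S) epoxy sulfone F6. In F6 the arenesulfonate withdraws electron density from C7, so the benzylic carbon has no advantage and the epoxide is no longer acid-labile. Treatment with LiN(SiMe3)2 closes the ring to the hydroxy sulfone F7. Mg in MeOH then cleaves both the C4–S bond and the aryl O–S bond to give the phenol F8, and silylation of the phenol (i-Pr3SiCl, imidazole) gives 23.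

**Step 11.**
- What may go wrong: hydrolytic or rearrangement-type opening of the electron-rich aryl epoxide in the aqueous oxidation medium or on isolation, slow loss of an aryl silyl ether at the basic pH, and oxidation of the terminal alkene when conversion is pushed.
- Fallback: the epoxide oxygen is introduced before the ether bond, under anhydrous conditions, setting out from 14 and alkoxide 16 and coming back at 19. Sharpless asymmetric epoxidation of 14 (Ti(O-i-Pr)4, L-(+)-diethyl tartrate, t-BuOOH, 4 Å molecular sieves, CH2Cl2, −20 °C) gives [(2S,3S)-3-[4-(triisopropylsilyloxy)phenyl]oxiran-2-yl]methanol F9. It is converted with 3-nitrobenzenesulfonyl chloride and Et3N into the epoxy 3-nitrobenzenesulfonate F10. Alkoxide 16 displaces the sulfonate at the primary carbon to give the epoxy ether sulfide F11, and buffered oxidation at sulfur (m-CPBA, 2 equiv, NaHCO3, CH2Cl2, 0 °C; the terminal alkene reacts far more slowly) gives 19.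

**Step 9.**
- What may go wrong: ionisation, solvolysis or elimination of the very electron-rich cinnamyl bromide before it is alkylated, attack at its benzylic terminus to give the branched ether, and sluggish reaction of the hindered secondary alkoxide.
- Fallback: a palladium-catalysed allylic etherification that avoids the halide, setting out from 14 and 11 and coming back at 17. Alcohol 14 is acetylated (Ac2O, pyridine) to (E)-3-[4-(triisopropylsilyloxy)phenyl]prop-2-enyl acetate F12. Alcohol 11 is treated with Et2Zn (0.5 equiv) and then with F12, Pd(OAc)2 (5 mol %) and 2-(di-tert-butylphosphino)biphenyl in THF at rt. The zinc alkoxide should attack the π-allyl palladium intermediate at its unsubstituted terminus and give the linear E ether 17.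

**Step 15.**
- What may go wrong: homodimerisation of 25 outrunning the cross reaction, or ruthenium-hydride-mediated migration of the terminal double bond before metathesis, which would give a side chain one carbon short.
- Fallback: an olefination without metathesis, setting out from 23 and 2 and coming back at 26. Lemieux–Johnson cleavage of 23 (OsO4 cat., NaIO4, 2,6-lutidine, dioxane–H2O) gives 2-{(2R,3R,5R)-5-{(R)-hydroxy[4-(triisopropylsilyloxy)phenyl]methyl}-2-[4-(triisopropylsilyloxy)phenyl]tetrahydro-2H-pyran-3-yl}acetaldehyde F13. Aldehyde 2 is reduced (NaBH4, MeOH) to [4-(triisopropylsilyloxy)phenyl]methanol F14, which with P(OEt)3 and ZnI2 gives diethyl {[4-(triisopropylsilyloxy)phenyl]methyl}phosphonate F15. Horner–Wadsworth–Emmons reaction of F15 (NaH, 2.2 equiv, THF, 0 °C → rt) with F13 should give the E alkene 26.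

## Further compounds

F1 | step 12 | methyl (E)-3-[4-(phenylsulfonyloxy)phenyl]prop-2-enoate | COC(=O)/C=C/c1ccc(OS(=O)(=O)c2ccccc2)cc1
F2 | step 12 | (E)-3-[4-(phenylsulfonyloxy)phenyl]prop-2-en-1-ol | OC/C=C/c1ccc(OS(=O)(=O)c2ccccc2)cc1
F3 | step 12 | (E)-3-[4-(phenylsulfonyloxy)phenyl]prop-2-enyl bromide | BrC/C=C/c1ccc(OS(=O)(=O)c2ccccc2)cc1
F4 | step 12 | 4-[(E)-3-{(1R,2R)-2-[(phenylsulfanyl)methyl]-1-[4-(triisopropylsilyloxy)phenyl]pent-4-enyloxy}prop-1-enyl]phenyl benzenesulfonate | C=CC[C@@H](CSc1ccccc1)[C@@H](OC/C=C/c1ccc(OS(=O)(=O)c2ccccc2)cc1)c1ccc(O[Si](C(C)C)(C(C)C)C(C)C)cc1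
F5 | step 12 | 4-[(E)-3-{(1R,2R)-2-[(phenylsulfonyl)methyl]-1-[4-(triisopropylsilyloxy)phenyl]pent-4-enyloxy}prop-1-enyl]phenyl benzenesulfonate | C=CC[C@@H](CS(=O)(=O)c1ccccc1)[C@@H](OC/C=C/c1ccc(OS(=O)(=O)c2ccccc2)cc1)c1ccc(O[Si](C(C)C)(C(C)C)C(C)C)cc1
F6 | step 12 | 4-[(2S,3S)-3-({(1R,2R)-2-[(phenylsulfonyl)methyl]-1-[4-(triisopropylsilyloxy)phenyl]pent-4-enyloxy}methyl)oxiran-2-yl]phenyl benzenesulfonate | C=CC[C@@H](CS(=O)(=O)c1ccccc1)[C@@H](OC[C@@H]1O[C@H]1c1ccc(OS(=O)(=O)c2ccccc2)cc1)c1ccc(O[Si](C(C)C)(C(C)C)C(C)C)cc1
F7 | step 12 | 4-[(R)-{(2R,3R,5R)-3-allyl-4-(phenylsulfonyl)-2-[4-(triisopropylsilyloxy)phenyl]tetrahydro-2H-pyran-5-yl}(hydroxy)methyl]phenyl benzenesulfonate (C4 epimers) | C=CC[C@H]1C(S(=O)(=O)c2ccccc2)[C@@H]([C@@H](O)c2ccc(OS(=O)(=O)c3ccccc3)cc2)CO[C@H]1c1ccc(O[Si](C(C)C)(C(C)C)C(C)C)cc1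
F8 | step 12 | 4-[(R)-{(2R,3S,5R)-3-allyl-2-[4-(triisopropylsilyloxy)phenyl]tetrahydro-2H-pyran-5-yl}(hydroxy)methyl]phenol | C=CC[C@H]1C[C@@H]([C@@H](O)c2ccc(O)cc2)CO[C@H]1c1ccc(O[Si](C(C)C)(C(C)C)C(C)C)cc1
F9 | step 11 | [(2S,3S)-3-[4-(triisopropylsilyloxy)phenyl]oxiran-2-yl]methanol | OC[C@@H]1O[C@H]1c1ccc(O[Si](C(C)C)(C(C)C)C(C)C)cc1
F10 | step 11 | [(2S,3S)-3-[4-(triisopropylsilyloxy)phenyl]oxiran-2-yl]methyl 3-nitrobenzenesulfonate | O=[N+]([O-])c1cccc(c1)S(=O)(=O)OC[C@@H]1O[C@H]1c1ccc(O[Si](C(C)C)(C(C)C)C(C)C)cc1
F11 | step 11 | triisopropyl{4-[(2S,3S)-3-({(1R,2R)-2-[(phenylsulfanyl)methyl]-1-[4-(triisopropylsilyloxy)phenyl]pent-4-enyloxy}methyl)oxiran-2-yl]phenoxy}silane | C=CC[C@@H](CSc1ccccc1)[C@@H](OC[C@@H]1O[C@H]1c1ccc(O[Si](C(C)C)(C(C)C)C(C)C)cc1)c1ccc(O[Si](C(C)C)(C(C)C)C(C)C)cc1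
F12 | step 9 | (E)-3-[4-(triisopropylsilyloxy)phenyl]prop-2-enyl acetate | CC(=O)OC/C=C/c1ccc(O[Si](C(C)C)(C(C)C)C(C)C)cc1
F13 | step 15 | 2-{(2R,3R,5R)-5-{(R)-hydroxy[4-(triisopropylsilyloxy)phenyl]methyl}-2-[4-(triisopropylsilyloxy)phenyl]tetrahydro-2H-pyran-3-yl}acetaldehyde | O=CC[C@H]1C[C@@H]([C@@H](O)c2ccc(O[Si](C(C)C)(C(C)C)C(C)C)cc2)CO[C@H]1c1ccc(O[Si](C(C)C)(C(C)C)C(C)C)cc1
F14 | step 15 | [4-(triisopropylsilyloxy)phenyl]methanol | OCc1ccc(O[Si](C(C)C)(C(C)C)C(C)C)cc1
F15 | step 15 | diethyl {[4-(triisopropylsilyloxy)phenyl]methyl}phosphonate | CCOP(=O)(Cc1ccc(O[Si](C(C)C)(C(C)C)C(C)C)cc1)OCC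
A1 | alternative 1 | 1,5-bis[(R)-4-benzyl-2-oxooxazolidin-3-yl]pentane-1,5-dione (glutaryl bis-imide) | O=C(CCCC(=O)N1[C@H](Cc2ccccc2)COC1=O)N1[C@H](Cc2ccccc2)COC1=O
A2 | alternative 1 | 4-(tert-butyldimethylsilyloxy)benzaldehyde | O=Cc1ccc(O[Si](C)(C)C(C)(C)C)cc1
A3 | alternative 1 | twofold-symmetric bis(anti-aldol) diol | CC(C)(C)[Si](C)(C)Oc1ccc(cc1)[C@H](O)[C@@H](C(=O)N1[C@H](Cc2ccccc2)COC1=O)C[C@H](C(=O)N1[C@H](Cc2ccccc2)COC1=O)[C@@H](O)c1ccc(O[Si](C)(C)C(C)(C)C)cc1
A4 | alternative 2 | (S)-{4-[4-(tert-butyldimethylsilyloxy)benzoyl]furan-2-yl}[4-(tert-butyldimethylsilyloxy)phenyl]methanol | O[C@H](c1cc(C(=O)c2ccc(O[Si](C)(C)C(C)(C)C)cc2)co1)c1ccc(O[Si](C)(C)C(C)(C)C)cc1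
A5 | alternative 2 | 2-aryl-5-aroyl-6-hydroxy-2H-pyran-3(6H)-one (C6 anomers) | O=C1C=C(C(=O)c2ccc(O[Si](C)(C)C(C)(C)C)cc2)C(O)O[C@H]1c1ccc(O[Si](C)(C)C(C)(C)C)cc1
A6 | alternative 3 | (1R,2S,E)-2-allyl-1,5-bis(4-acetoxyphenyl)pent-4-enyl acetate | C=CC[C@@H](C/C=C/c1ccc(OC(C)=O)cc1)[C@@H](OC(C)=O)c1ccc(OC(C)=O)cc1
A7 | alternative 3 | trans-4-aryl-5-alkyl-1,3-dioxane | C=CC[C@@H](C[C@H]1[C@@H](OCOC1)c1ccc(OC(C)=O)cc1)[C@@H](OC(C)=O)c1ccc(OC(C)=O)cc1
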